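## Retrosynthetic overview
1. The C7 carbinol comes from a chelate-controlled hydride reduction of the (8S)-α-aryloxy ketone. The same hydride also removes the acetate from the ring A phenol.
2. The C8–O(aryl) bond comes from a Mitsunobu inversion of an (R)-α-hydroxy ketone with (E)-4-propenylsyringol, which is made from 4-allylsyringol by alkene isomerisation.
3. The key C7–C8 bond joins two carbonyl carbons. An enzyme-bound acyl anion (the ThDP Breslow enaminol of O-acetylsyringaldehyde) adds to acetaldehyde, and this event sets C8 as R.
4. No ring is formed. Ring A (from syringaldehyde) and ring B (from 4-allyl-2,6-dimethoxyphenol) are both bought intact.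

Assumption: recombinant benzaldehyde lyase (Pseudomonas fluorescens, His-tagged, purified) is treated as a purchasable or routinely expressed catalyst, and its preparation is not counted as a step.

Locants: C7 is the carbinol carbon, C8 the ether-bearing carbon and C9 the methyl. Ring A carries the free phenol and ring B the propenyl group. The target is (7R,8S), the erythro isomer.

## Route

**Step 1**
Reactants: 1 4-allyl-2,6-dimethoxyphenol
Product: 2 (E)-2,6-dimethoxy-4-(prop-1-en-1-yl)phenol
Conditions: RuHCl(CO)(PPh3)3 (0.5 mol %), toluene, 80 °C, 4 h; recrystallise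
Reagents that add atoms: none
Why: Ruthenium-hydride alkene isomerisation (hydrometalation/β-hydride elimination) moves the terminal alkene into conjugation with the arene and equilibrates it to the favoured E-styrene (about 97:3), tolerates the free phenol, makes no stereocentre, and leaves a few percent of Z isomer that is removed by crystallisation here or at ketone 9.

**Step 2**
Reactants: 3 syringaldehyde (4-hydroxy-3,5-dimethoxybenzaldehyde)
Product: 4 4-formyl-2,6-dimethoxyphenyl acetate
Conditions: Ac2O (1.2 equiv), pyridine, cat. DMAP, rt
Reagents that add atoms: acetic anhydride CC(=O)OC(C)=O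
Why: Nucleophile-catalysed O-acylation masks the acidic ring A phenol (pKa about 7.4) so that it cannot act as the pronucleophile in step 4, and the acetate is chosen because it stays close in size to a methoxy group for the enzyme and is removed by the hydride of step 5 without an extra step.

**Step 3 (key step)**
Reactants: 4 4-formyl-2,6-dimethoxyphenyl acetate; 5 acetaldehyde
Product: 7 (R)-4-(2-hydroxypropanoyl)-2,6-dimethoxyphenyl acetate, via ThDP-bound Breslow enaminol 6 (not isolated)
Conditions: benzaldehyde lyase, ThDP (0.15 mM), MgSO4 (2.5 mM), KH2PO4/K2HPO4 buffer (50 mM, pH 7.0), 20% v/v DMSO, 4 (20 mM), 5 (10 equiv, fed in portions), 30 °C, 24–48 h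
Reagents that add atoms: none
Why: In this enzymatic asymmetric cross-benzoin (acyloin) carboligation the ThDP ylide adds to the formyl group of 4 and proton loss gives Breslow enaminol 6, an acyl anion equivalent whose former carbonyl carbon is now nucleophilic, and the lyase pocket (which takes 3,5-dimethoxy- and 3,4,5-trimethoxybenzaldehyde as donors and small aliphatic aldehydes as acceptors) presents the Si face of acetaldehyde, so C8 forms as R in typically >97% ee while excess acetaldehyde drains any reversibly formed homo-benzoin.

**Step 4**
Reactants: 7 (R)-4-(2-hydroxypropanoyl)-2,6-dimethoxyphenyl acetate; 2 (E)-2,6-dimethoxy-4-(prop-1-en-1-yl)phenol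
Product: 9 4-[(2S)-2-{2,6-dimethoxy-4-[(E)-prop-1-enyl]phenoxy}propanoyl]-2,6-dimethoxyphenyl acetate, via alkoxyphosphonium phenoxide ion pair 8 (not isolated)
Conditions: 2 (1.2 equiv), PPh3 (1.3 equiv), DIAD (1.3 equiv, added last, dropwise), THF, 0 °C → rt
Reagents that add atoms: none
Why: In this Mitsunobu etherification the phenoxide of 2 (pKa about 10) displaces Ph3P=O from alkoxyphosphonium 8 in an SN2 step accelerated by the adjacent carbonyl, so C8 is inverted cleanly from R to S, and the nearly neutral medium leaves the enolisable α-centre, the aryl acetate and the styrene untouched.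

**Step 5**
Reactants: 9 4-[(2S)-2-{2,6-dimethoxy-4-[(E)-prop-1-enyl]phenoxy}propanoyl]-2,6-dimethoxyphenyl acetate
Product: 11 4-[(1R,2S)-1-hydroxy-2-{2,6-dimethoxy-4-[(E)-prop-1-enyl]phenoxy}propyl]-2,6-dimethoxyphenol (target), via erythro alcohol acetate 10 (not isolated)
Conditions: LiAlH4 (2 equiv), Et2O/THF 4:1, −78 → 0 °C; aq. potassium sodium tartrate work-up (near neutral)
Reagents that add atoms: none
Why: In this Cram-chelate-controlled hydride reduction followed by reductive ester cleavage, Li+ ties the ketone oxygen to the C8 ether oxygen (Lewis basic because the two ortho methoxy groups twist it out of conjugation), hydride enters from the face carrying the C8 hydrogen rather than the methyl and sets C7 as R (erythro, expected about 8–10:1, threo isomer removed by chromatography), and on warming the same reagent cleaves the acetate of 10 to the free phenol without touching C8 or the alkene.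

## Compound list
1 | 4-allyl-2,6-dimethoxyphenol | C=CCc1cc(OC)c(O)c(OC)c1 | starting material
2 | (E)-2,6-dimethoxy-4-(prop-1-en-1-yl)phenol | C/C=C/c1cc(OC)c(O)c(OC)c1 | intermediate
3 | syringaldehyde | O=Cc1cc(OC)c(O)c(OC)c1 | starting material
4 | 4-formyl-2,6-dimethoxyphenyl acetate | CC(=O)Oc1c(OC)cc(C=O)cc1OC | intermediate
5 | acetaldehyde | CC=O | starting material
6 | ThDP-bound Breslow enaminol of 4 (C2 of the thiazoline ring doubly bonded to the C(OH)Ar carbon) | Cc1ncc(CN2C(C)=C(CCOP(=O)(O)OP(=O)(O)O)SC2=C(O)c2cc(OC)c(OC(C)=O)c(OC)c2)c(N)n1 | intermediate (not isolated)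
7 | (R)-4-(2-hydroxypropanoyl)-2,6-dimethoxyphenyl acetate | C[C@@H](O)C(=O)c1cc(OC)c(OC(C)=O)c(OC)c1 | intermediate
8 | (R)-alkoxytriphenylphosphonium ion of 7 paired with the phenoxide of 2 | C[C@@H](O[P+](c1ccccc1)(c1ccccc1)c1ccccc1)C(=O)c1cc(OC)c(OC(C)=O)c(OC)c1.C/C=C/c1cc(OC)c([O-])c(OC)c1 | intermediate (not isolated)
9 | 4-[(2S)-2-{2,6-dimethoxy-4-[(E)-prop-1-enyl]phenoxy}propanoyl]-2,6-dimethoxyphenyl acetate | C/C=C/c1cc(OC)c(O[C@@H](C)C(=O)c2cc(OC)c(OC(C)=O)c(OC)c2)c(OC)c1 | intermediate
10 | 4-[(1R,2S)-1-hydroxy-2-{2,6-dimethoxy-4-[(E)-prop-1-enyl]phenoxy}propyl]-2,6-dimethoxyphenyl acetate | C/C=C/c1cc(OC)c(O[C@@H](C)[C@H](O)c2cc(OC)c(OC(C)=O)c(OC)c2)c(OC)c1 | intermediate (not isolated)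
11 | 4-[(1R,2S)-1-hydroxy-2-{2,6-dimethoxy-4-[(E)-prop-1-enyl]phenoxy}propyl]-2,6-dimethoxyphenol | C/C=C/c1cc(OC)c(O[C@@H](C)[C@H](O)c2cc(OC)c(O)c(OC)c2)c(OC)c1 | target

## Count and risks
Total steps: 5. Longest linear sequence: 4 (3 → 4 → 7 → 9 → 11). Step 1 lies on the short branch.

**Step 3 (most at risk).** The para-acetoxy donor is an untested substrate for the lyase. The activated aryl ester may also hydrolyse slowly in the buffer.
- The fallback sets out from 3 and 5 and comes back at 7. It makes the C–C bond before protection.
- Unprotected syringaldehyde 3 is used as the donor with the same lyase at pH 7.0. About half of the phenol stays protonated there, and 4-hydroxybenzaldehyde-type donors are accepted by this enzyme.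
- This gives (R)-2-hydroxy-1-(4-hydroxy-3,5-dimethoxyphenyl)propan-1-one F1.
- The acidic phenol of F1 is then acetylated selectively as its phenolate (Ac2O 1.05 equiv, aq. NaHCO3/EtOAc, 0 °C). The neutral secondary alcohol does not react, and the product is 7.

**Step 4.** The di-ortho-substituted phenol is a hindered nucleophile. Acetyl transfer from the activated aryl acetate to the phenoxide, or partial racemisation at C8, could erode yield or ee.
- The fallback sets out from 7 and comes back at 9. It replaces the redox condensation by activation and then displacement.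
- Compound 7 is mesylated (MsCl, Et3N, CH2Cl2, −20 °C) to (R)-1-(4-acetoxy-3,5-dimethoxyphenyl)-1-oxopropan-2-yl methanesulfonate F2.
- F2 is displaced by the pre-formed caesium phenoxide of 2 (Cs2CO3, MeCN, 0 °C) in a fast α-keto SN2 reaction with inversion, giving 9.

**Step 5.** Chelation by an aryl ether oxygen may be weaker than hoped, which would lower the erythro:threo ratio. Once the phenoxide is free, loss of the benzylic oxygen through a quinone methide is also possible.
- The fallback sets out from 9 and comes back at 11, passing through 10, which is now isolated. It switches from substrate control to catalyst control.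
- Noyori–Ikariya transfer hydrogenation with RuCl[(S,S)-TsDPEN](p-cymene) (1 mol %) in HCO2H/Et3N 5:2 at rt delivers hydride to the face that gives 7R. This is the same spatial sense as (S)-1-phenylethanol from acetophenone; the descriptor changes because C8 outranks the aryl group.
- The catalyst is expected to override the modest Felkin bias of the substrate, which favours the threo isomer.
- Compound 10 is then deacetylated with K2CO3 in MeOH at 0 °C to give 11.
- This fallback makes no new compound (entry F0).

## Further compounds
F1 | step 3 | (R)-2-hydroxy-1-(4-hydroxy-3,5-dimethoxyphenyl)propan-1-one | C[C@@H](O)C(=O)c1cc(OC)c(O)c(OC)c1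
F2 | step 4 | (R)-1-(4-acetoxy-3,5-dimethoxyphenyl)-1-oxopropan-2-yl methanesulfonate | C[C@@H](OS(C)(=O)=O)C(=O)c1cc(OC)c(OC(C)=O)c(OC)c1
F0 | step 5 | none | none
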